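**Retrosynthetic overview**
- The target is the (2S)-flavanone. Its two free phenols (O5, O2') come from benzyl ethers by a final hydrogenolysis, and the C4 ketone from DDQ oxidation of a C4 methyl ether.
- The strategy rests on ring C (O1, C2, C3, C4, fused to ring A at C4a and C8a): O1–C8a–C4a–C4 is a ring A salicylaldehyde at the C4-methoxy ortho-quinone methide level, and C2–C3 is the vinyl group of a ring B styrene. Bonds C3–C4 and O1–C2 are cut together (inverse-demand oxa-[4+2], chiral phosphoric acid).
- Ring A aldehyde 10 comes from 2,3,4-trimethoxybenzaldehyde (bromination, Dakin, benzylation, Br to OH, ortho-formylation). Styrene 13 comes from 2-hydroxy-6-methoxybenzaldehyde (benzylation, Wittig).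
- Rings A and B are bought as arenes; ring C is the only ring formed, in step 8.

Key step: step 8

Assumption: which antipode of the phosphoric acid leads to the 2S series cannot be predicted with confidence; the choice is fixed by the first run, and the route is written for the antipode that delivers this series.

**Route**

Step 1
Reactants: 1 2,3,4-trimethoxybenzaldehyde
Product: 2 5-bromo-2,3,4-trimethoxybenzaldehyde
Conditions: NBS (1.05 equiv), MeCN, rt
Reagents that add atoms: N-bromosuccinimide, O=C1CCC(=O)N1Br
Why: Electrophilic aromatic bromination; C5 is ortho to the 4-methoxy group, para to the 2-methoxy group and meta to the formyl group, whereas C6 is ortho to the formyl group and activated only by the twisted 3-methoxy group, so bromine should enter at C5.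

Step 2
Reactants: 2 5-bromo-2,3,4-trimethoxybenzaldehyde
Product: 4 5-bromo-2,3,4-trimethoxyphenol, via aryl formate 3 (not isolated)
Conditions: 30% H2O2, H2SO4 (cat.), MeOH, rt
Reagents that add atoms: hydrogen peroxide, OO
Why: Acid-catalysed Dakin oxidation; the peroxide adduct of the aldehyde rearranges with migration of the electron-rich aryl group (Baeyer–Villiger type) to formate 3, which is methanolysed in the same pot.

Step 3
Reactants: 4 5-bromo-2,3,4-trimethoxyphenol
Product: 5 1-(benzyloxy)-5-bromo-2,3,4-trimethoxybenzene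
Conditions: BnBr, K2CO3, DMF, rt
Reagents that add atoms: benzyl bromide, BrCc1ccccc1
Why: Williamson ether synthesis of the phenoxide with a reactive benzylic halide; no other nucleophilic site is present.

Step 4
Reactants: 5 1-(benzyloxy)-5-bromo-2,3,4-trimethoxybenzene
Product: 8 5-(benzyloxy)-2,3,4-trimethoxyphenol, via aryllithium 6 (not isolated), via dimethyl arylboronate 7 (not isolated)
Conditions: n-BuLi, THF, −78 °C; B(OMe)3, −78 °C to rt; AcOH, 30% H2O2, 0 °C to rt
Reagents that add atoms: hydrogen peroxide, OO
Why: Bromine–lithium exchange at −78 °C is much faster than benzylic deprotonation of the benzyl ether, the aryllithium is trapped as the boronate, and peroxide oxidation (1,2-shift of aryl from boron to oxygen) puts the hydroxyl on the former C–Br carbon.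

Step 5
Reactants: 8 5-(benzyloxy)-2,3,4-trimethoxyphenol
Product: 10 6-(benzyloxy)-2-hydroxy-3,4,5-trimethoxybenzaldehyde, via salicyl alcohol 9 (not isolated)
Conditions: MgCl2, Et3N, (CH2O)n, MeCN, reflux
Reagents that add atoms: paraformaldehyde (as formaldehyde), C=O
Why: Magnesium-mediated ortho-formylation of a phenol (Casnati–Skattebøl reaction); the magnesium phenoxide delivers formaldehyde to the only free ring position, ortho to the OH, and a second formaldehyde oxidises salicyl alcohol 9 by hydride transfer.

Step 6
Reactants: 11 2-hydroxy-6-methoxybenzaldehyde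
Product: 12 2-(benzyloxy)-6-methoxybenzaldehyde
Conditions: BnBr, K2CO3, DMF, rt to 50 °C
Reagents that add atoms: benzyl bromide, BrCc1ccccc1
Why: Williamson ether synthesis; the chelated phenol is still alkylated cleanly in DMF with carbonate.

Step 7
Reactants: 12 2-(benzyloxy)-6-methoxybenzaldehyde
Product: 13 1-(benzyloxy)-2-ethenyl-3-methoxybenzene
Conditions: Ph3PCH3Br, KOtBu, THF, 0 °C to rt
Reagents that add atoms: methyltriphenylphosphonium bromide, C[P+](c1ccccc1)(c1ccccc1)c1ccccc1.[Br-]
Why: Wittig methylenation of a non-enolisable aryl aldehyde with the unstabilised ylide; the hindered carbonyl still reacts because the ylide is small.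

Step 8
Reactants: 10 6-(benzyloxy)-2-hydroxy-3,4,5-trimethoxybenzaldehyde; 13 1-(benzyloxy)-2-ethenyl-3-methoxybenzene; 14 trimethyl orthoformate
Product: 17 (2S,4S)-5-(benzyloxy)-2-[2-(benzyloxy)-6-methoxyphenyl]-4,6,7,8-tetramethoxychromane, via dimethyl acetal 15 (not isolated), via methoxy ortho-quinone methide 16 (not isolated)
Conditions: TRIP [3,3'-bis(2,4,6-triisopropylphenyl)-1,1'-binaphthyl-2,2'-diyl hydrogen phosphate] (10 mol %, antipode that gives the 2S series), 5 Å MS, PhMe, −30 °C, slow addition of 13
Reagents that add atoms: trimethyl orthoformate 14, COC(OC)OC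
Why: Proposed new method: the acid turns 10 and 14 into acetal 15, which loses methanol to the C4-methoxy ortho-quinone methide 16; its O-protonated form (a hydroxyaryl oxocarbenium ion) is held by the chiral phosphate as a hydrogen-bonded ion pair, the styrene CH2 (C3) adds to C4, and the phenol oxygen O1 captures the benzylic cation at C2. The closest known reactions are the achiral acid-promoted union of salicylaldehydes, orthoformates and styrenes to 2,4-cis-4-alkoxyflavans and the chiral phosphoric acid catalysed [4+2] reactions of ortho-quinone methides from ortho-hydroxybenzyl alcohols; the enantioselective acetal-derived version with a simple styrene has not been shown. Ring C closes by an asynchronous inverse-demand oxa-[4+2] cycloaddition, C3–C4 first and then O1–C2 as a six-membered capture of the cation by the phenol (6-exo with respect to the quinoid C2=C1' bond). C2 is set in this O1–C2 closure inside the phosphate ion pair, which binds the phenol O–H and the cation and leaves one face of C2 open; C4 follows from the endo arrangement (2,4-cis) and is removed in step 9, so only the sense at C2 has to be controlled. Regiochemistry is fixed by polarity (C4 is the electrophilic end of the heterodiene, the terminal CH2 the nucleophilic end of the styrene, and the C2 cation is stabilised by both ortho oxygens of ring B), and site selectivity by the single free phenol, since O5 and O2' are benzylated and no second closure to a bridged ketal can occur. The weak acid, low temperature, sieves that take up methanol and slow addition of 13 are meant to keep styrene oligomerisation and reionisation of C2–O1 slower than the cycloaddition.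

Step 9
Reactants: 17 (2S,4S)-5-(benzyloxy)-2-[2-(benzyloxy)-6-methoxyphenyl]-4,6,7,8-tetramethoxychromane
Product: 19 (2S)-5-(benzyloxy)-2-[2-(benzyloxy)-6-methoxyphenyl]-6,7,8-trimethoxychroman-4-one, via C4 hemiketal 18 (not isolated)
Conditions: DDQ (1.3 equiv), CH2Cl2/H2O (18:1), 0 °C to rt
Reagents that add atoms: water, O
Why: Benzylic oxidation with DDQ, as known for 4-alkoxyflavans; hydride is taken from C4 (benzylic to the penta-oxygenated ring A and bearing the methoxy group), the oxocarbenium ion adds water to hemiketal 18, and loss of methanol gives the ketone while C2 is not involved.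

Step 10
Reactants: 19 (2S)-5-(benzyloxy)-2-[2-(benzyloxy)-6-methoxyphenyl]-6,7,8-trimethoxychroman-4-one
Product: 20 (2S)-5-hydroxy-2-(2-hydroxy-6-methoxyphenyl)-6,7,8-trimethoxychroman-4-one
Conditions: H2 (1 atm), Pd/C (10%), EtOAc, rt
Reagents that add atoms: none
Why: Catalytic hydrogenolysis of two aryl benzyl ethers under neutral conditions, which avoids the acid- or base-induced ring opening to the chalcone that would racemise C2; methyl ethers and the ketone should survive short exposure.

**Compound list**
1 | 2,3,4-trimethoxybenzaldehyde | COc1ccc(C=O)c(OC)c1OC | starting material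
2 | 5-bromo-2,3,4-trimethoxybenzaldehyde | COc1c(Br)cc(C=O)c(OC)c1OC | intermediate
3 | 5-bromo-2,3,4-trimethoxyphenyl formate | COc1c(Br)cc(OC=O)c(OC)c1OC | intermediate (not isolated)
4 | 5-bromo-2,3,4-trimethoxyphenol | COc1c(Br)cc(O)c(OC)c1OC | intermediate
5 | 1-(benzyloxy)-5-bromo-2,3,4-trimethoxybenzene | COc1c(Br)cc(OCc2ccccc2)c(OC)c1OC | intermediate
6 | [5-(benzyloxy)-2,3,4-trimethoxyphenyl]lithium | COc1c([Li])cc(OCc2ccccc2)c(OC)c1OC | intermediate (not isolated)
7 | dimethyl [5-(benzyloxy)-2,3,4-trimethoxyphenyl]boronate | COB(OC)c1cc(OCc2ccccc2)c(OC)c(OC)c1OC | intermediate (not isolated)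
8 | 5-(benzyloxy)-2,3,4-trimethoxyphenol | COc1c(O)cc(OCc2ccccc2)c(OC)c1OC | intermediate
9 | 3-(benzyloxy)-2-(hydroxymethyl)-4,5,6-trimethoxyphenol | OCc1c(O)c(OC)c(OC)c(OC)c1OCc1ccccc1 | intermediate (not isolated)
10 | 6-(benzyloxy)-2-hydroxy-3,4,5-trimethoxybenzaldehyde | O=Cc1c(O)c(OC)c(OC)c(OC)c1OCc1ccccc1 | intermediate
11 | 2-hydroxy-6-methoxybenzaldehyde | COc1cccc(O)c1C=O | starting material
12 | 2-(benzyloxy)-6-methoxybenzaldehyde | COc1cccc(OCc2ccccc2)c1C=O | intermediate
13 | 1-(benzyloxy)-2-ethenyl-3-methoxybenzene | COc1cccc(OCc2ccccc2)c1C=C | intermediate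
14 | trimethyl orthoformate | COC(OC)OC | starting material
15 | 3-(benzyloxy)-2-(dimethoxymethyl)-4,5,6-trimethoxyphenol | COC(OC)c1c(O)c(OC)c(OC)c(OC)c1OCc1ccccc1 | intermediate (not isolated)
16 | 5-(benzyloxy)-2,3,4-trimethoxy-6-(methoxymethylidene)cyclohexa-2,4-dien-1-one | COC=C1C(=O)C(OC)=C(OC)C(OC)=C1OCc1ccccc1 | intermediate (not isolated)
17 | (2S,4S)-5-(benzyloxy)-2-[2-(benzyloxy)-6-methoxyphenyl]-4,6,7,8-tetramethoxychromane (2,4-cis) | COc1cccc(OCc2ccccc2)c1[C@@H]1C[C@H](OC)c2c(OCc3ccccc3)c(OC)c(OC)c(OC)c2O1 | intermediate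
18 | (2S)-5-(benzyloxy)-2-[2-(benzyloxy)-6-methoxyphenyl]-4,6,7,8-tetramethoxychroman-4-ol (C4 hemiketal, either epimer) | COc1cccc(OCc2ccccc2)c1[C@@H]1CC(O)(OC)c2c(OCc3ccccc3)c(OC)c(OC)c(OC)c2O1 | intermediate (not isolated)
19 | (2S)-5-(benzyloxy)-2-[2-(benzyloxy)-6-methoxyphenyl]-6,7,8-trimethoxychroman-4-one | COc1cccc(OCc2ccccc2)c1[C@@H]1CC(=O)c2c(OCc3ccccc3)c(OC)c(OC)c(OC)c2O1 | intermediate
20 | (2S)-5-hydroxy-2-(2-hydroxy-6-methoxyphenyl)-6,7,8-trimethoxychroman-4-one | COc1cccc(O)c1[C@@H]1CC(=O)c2c(O)c(OC)c(OC)c(OC)c2O1 | target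

**Totals**
Total step count: 10. Longest linear sequence: 8 (steps 1–5, 8, 9, 10).

**Steps most likely to fail**

1. Step 8 (proposed new method). The phosphate ion pair may give poor facial selectivity at C2, the acid may oligomerise the very electron-rich styrene before it is captured, or C2–O1 may reionise and erode the enantiomeric purity.
Fallback (known chemistry, no cycloaddition): setting out from 10 and 12, addition of MeMgBr (excess, THF, 0 °C) to 10 should give 3-(benzyloxy)-2-(1-hydroxyethyl)-4,5,6-trimethoxyphenol F1. Benzylic oxidation with MnO2 in CH2Cl2 should give 1-[6-(benzyloxy)-2-hydroxy-3,4,5-trimethoxyphenyl]ethan-1-one F2. Claisen–Schmidt condensation of this ketone with aldehyde 12 (KOH, EtOH, rt) should give (E)-1-[6-(benzyloxy)-2-hydroxy-3,4,5-trimethoxyphenyl]-3-[2-(benzyloxy)-6-methoxyphenyl]prop-2-en-1-one F3. Oxa-Michael ring closure (NaOAc, EtOH, reflux) should give racemic 5-(benzyloxy)-2-[2-(benzyloxy)-6-methoxyphenyl]-6,7,8-trimethoxychroman-4-one F4. Preparative HPLC on a chiral stationary phase separates the (2S)-enantiomer, which is compound 19, from (2R)-5-(benzyloxy)-2-[2-(benzyloxy)-6-methoxyphenyl]-6,7,8-trimethoxychroman-4-one F5, which can be racemised with base through the chalcone and recycled. The route is rejoined at 19, before step 10.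

2. Step 9. DDQ may abstract hydride at C2 instead of C4, dehydrogenate further to the flavone or flavylium level, or attack a benzyl ether.
Fallback: setting out from 17, acid-catalysed exchange of the C4 methoxy group for hydroxyl (TsOH cat., THF/H2O, rt, through the C4 benzylic cation) should give (2S)-5-(benzyloxy)-2-[2-(benzyloxy)-6-methoxyphenyl]-6,7,8-trimethoxychroman-4-ol F6 as a mixture of C4 epimers. Dess–Martin periodinane in CH2Cl2 then oxidises the alcohol to 19, where the route is rejoined.

3. Step 10. Reductive cleavage of the benzylic C2–O1 bond (ring opening to the dihydrochalcone) or reduction of the ketone may compete with debenzylation.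
Fallback: setting out from 19, non-reductive debenzylation with BCl3 and pentamethylbenzene as cation scavenger (CH2Cl2, −78 °C, short reaction time to protect C2) should give 20 directly. The 5-benzyl ether is cleaved with chelation assistance by the C4 carbonyl and the methyl ethers are left intact at this temperature. No new compound is made.

**Further compounds**
F1 | step 8 | 3-(benzyloxy)-2-(1-hydroxyethyl)-4,5,6-trimethoxyphenol (racemic) | CC(O)c1c(O)c(OC)c(OC)c(OC)c1OCc1ccccc1
F2 | step 8 | 1-[6-(benzyloxy)-2-hydroxy-3,4,5-trimethoxyphenyl]ethan-1-one | CC(=O)c1c(O)c(OC)c(OC)c(OC)c1OCc1ccccc1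
F3 | step 8 | (E)-1-[6-(benzyloxy)-2-hydroxy-3,4,5-trimethoxyphenyl]-3-[2-(benzyloxy)-6-methoxyphenyl]prop-2-en-1-one | COc1cccc(OCc2ccccc2)c1/C=C/C(=O)c1c(O)c(OC)c(OC)c(OC)c1OCc1ccccc1
F4 | step 8 | racemic 5-(benzyloxy)-2-[2-(benzyloxy)-6-methoxyphenyl]-6,7,8-trimethoxychroman-4-one | COc1cccc(OCc2ccccc2)c1C1CC(=O)c2c(OCc3ccccc3)c(OC)c(OC)c(OC)c2O1
F5 | step 8 | (2R)-5-(benzyloxy)-2-[2-(benzyloxy)-6-methoxyphenyl]-6,7,8-trimethoxychroman-4-one | COc1cccc(OCc2ccccc2)c1[C@H]1CC(=O)c2c(OCc3ccccc3)c(OC)c(OC)c(OC)c2O1
F6 | step 9 | (2S)-5-(benzyloxy)-2-[2-(benzyloxy)-6-methoxyphenyl]-6,7,8-trimethoxychroman-4-ol (C4 epimers) | COc1cccc(OCc2ccccc2)c1[C@@H]1CC(O)c2c(OCc3ccccc3)c(OC)c(OC)c(OC)c2O1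
F0 | step 10 | none | none
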